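**Retrosynthetic overview**

1. Oxane numbering used throughout: O1, C2 (aryl), C3 (arylpropenyl), C4, C5 (bears the carbinol carbon C7), C6. Late simplifications: phenols ⇐ aryl TBS ethers; (E)-arylpropenyl ⇐ its (Z) isomer; C7 carbinol ⇐ aryl ketone; C5–H ⇐ C5=C6 of a β-alkoxy enone.
2. Key disconnection: O1–C2 and C3–C4 together, by an inverse-electron-demand hetero-Diels–Alder reaction of a 2-aroylacrolein (O1=C6–C5=C4, made in the flask) with one alkene (C2=C3) of a (1Z,4Z)-1,5-diarylpenta-1,4-diene.
3. Enabling feature: all three ring substituents are cis, and the cis H/H pair on the C2–C3 edge of the oxane is a Z-alkene in disguise. The C3 side chain is the untouched second half of a twofold-symmetric skipped diene, and C7 at the ketone level activates the C4=C5–C6=O1 oxadiene.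
4. Ring order: the oxane is the only ring made (step 3, sets C2 and C3); C5 (step 4) and C7 (step 5) follow.
5. Both partners come from 4-silyloxybenzaldehyde: the diene by a double Wittig reaction that uses two equivalents of the aldehyde, the oxadiene precursor by addition of dilithiated 2-bromoallyl alcohol.

Key step: step 3

Notes: TBS = tert-butyldimethylsilyl, TBSO = tert-butyldimethylsilyloxy. CrCl(L) = CrCl(C27H29NO2), the chloride complex of trivalent chromium with the doubly deprotonated tridentate Schiff base of 3-(1-adamantyl)-2-hydroxy-5-methylbenzaldehyde and (1R,2S)-1-aminoindan-2-ol.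

Assumption: the sense of asymmetric induction of CrCl(L) in step 3 is taken by analogy with its enal–vinyl ether cycloadditions; should the opposite sense be found, the complex from (1S,2R)-1-aminoindan-2-ol is used instead, with no other change.

**Route**

Step 1
Reactants: 1 4-(tert-butyldimethylsilyloxy)benzaldehyde; 2 propane-1,3-diylbis(triphenylphosphonium) dibromide
Product: 4 (1Z,4Z)-1,5-bis[4-(TBSO)phenyl]penta-1,4-diene, via bis-ylide 3 (not isolated)
Conditions: 2 (1.0 equiv), NaN(SiMe3)2 (2.0 equiv), THF, −78 → 0 °C; then 1 (2.0 equiv in all), −78 °C → rt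
Reagents that add atoms: second equivalent of 4-(tert-butyldimethylsilyloxy)benzaldehyde (1), CC(C)(C)[Si](C)(C)Oc1ccc(C=O)cc1
Why: Double Wittig olefination in which each of the two ylide carbons of the non-stabilised bis-ylide takes up one molecule of the aryl aldehyde under lithium-free conditions should pass through kinetically formed cis-oxaphosphetanes and give both alkenes Z; E-containing isomers are to be removed on AgNO3-impregnated silica, because they would react faster in step 3.

Step 2
Reactants: 5 2-bromoprop-2-en-1-ol; 1 4-(tert-butyldimethylsilyloxy)benzaldehyde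
Product: 7 rac-1-[4-(TBSO)phenyl]-2-methylidenepropane-1,3-diol, via dilithio allyl alkoxide 6 (not isolated)
Conditions: 5, t-BuLi (3.0 equiv), Et2O, −78 → 0 °C; then 1 (1.0 equiv), −78 °C; H2O
Reagents that add atoms: none
Why: Bromine–lithium exchange on the lithium alkoxide gives a 2-lithioallyl alkoxide that adds 1,2 to the aldehyde (organolithium carbonyl addition); the new carbinol centre is left racemic on purpose, since step 3 oxidises it away.

Step 3
Reactants: 7 rac-1-[4-(TBSO)phenyl]-2-methylidenepropane-1,3-diol; 4 (1Z,4Z)-1,5-bis[4-(TBSO)phenyl]penta-1,4-diene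
Product: 9 (2R,3S)-5-[4-(TBSO)benzoyl]-2-[4-(TBSO)phenyl]-3-{(2Z)-3-[4-(TBSO)phenyl]prop-2-en-1-yl}-3,4-dihydro-2H-pyran, via 2-aroylacrolein 8 (not isolated)
Conditions: Dess–Martin periodinane (2.4 equiv), CH2Cl2, −20 → 0 °C; pentane, cold filtration; then 4 (2.0 equiv), CrCl(L) (10 mol %), 4 Å MS, CH2Cl2, −30 °C
Reagents that add atoms: none
Why: Proposed new method: double oxidation of 7 unmasks the 2-aroylacrolein 8, whose formyl oxygen binds the trivalent chromium Lewis acid in the s-cis form, so that O=CH–C=CH2 acts as an electron-poor 1-oxadiene toward one (Z)-aryl alkene of 4 in an asynchronous but concerted, suprafacial inverse-electron-demand hetero-Diels–Alder reaction; the C3–C4 bond leads and the O1–C2 bond completes the six-membered dihydropyran ring in the same intermolecular [4+2] event, with no separate exo or endo closure. The closest known reactions are the thermal [4+2] additions of 2-methylene-1,3-dicarbonyl compounds to styrenes and the enantioselective additions of enals to vinyl ethers under tridentate Schiff-base chromium chloride complexes of this type; the new part is the combination of a 2-acyl enal, a Z-styrene without heteroatom donor and enantiocontrol. The cis relation of C2 and C3 is fixed by the Z geometry of the alkene, transferred stereospecifically, and their absolute configuration (2R,3S) by the chiral ligand, which shields one face of the chromium-bound oxadiene. Regiochemistry (O1 to the benzylic carbon) follows from the larger HOMO coefficient at the non-benzylic alkene carbon and the aryl-stabilised positive character at C2; reaction through the formyl rather than the aroyl oxadiene rests on the unhindered, metal-bound aldehyde and on the deactivation of the ketone by its 4-silyloxyphenyl group. Site selectivity is no issue because the two alkenes of 4 are equivalent by symmetry, a twofold excess of 4 suppresses double addition, and the aroyl carbonyl is at once the activating group and the future carbinol carbon.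

Step 4
Reactants: 9 (2R,3S)-5-[4-(TBSO)benzoyl]-2-[4-(TBSO)phenyl]-3-{(2Z)-3-[4-(TBSO)phenyl]prop-2-en-1-yl}-3,4-dihydro-2H-pyran
Product: 11 (2R,3S,5R)-5-[4-(TBSO)benzoyl]-2-[4-(TBSO)phenyl]-3-{(2Z)-3-[4-(TBSO)phenyl]prop-2-en-1-yl}oxane, via lithium enolate 10 (not isolated)
Conditions: LiBH(s-Bu)3 (1.05 equiv), THF, −78 °C; then AcOH, THF, −78 °C
Reagents that add atoms: none
Why: Conjugate (1,4) hydride reduction of the β-alkoxy enone by the hindered borohydride at the unhindered C6, as known for dihydropyranones, gives enolate 10, and kinetic C-protonation at −78 °C from the face opposite the cis C2 and C3 substituents (the pseudoaxial C3 chain shields the other face) should set C5 as R and the all-cis ring, which is then kept away from base because C5 is epimerisable and the β-alkoxy ketone could open by retro-oxa-Michael reaction.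

Step 5
Reactants: 11 (2R,3S,5R)-5-[4-(TBSO)benzoyl]-2-[4-(TBSO)phenyl]-3-{(2Z)-3-[4-(TBSO)phenyl]prop-2-en-1-yl}oxane
Product: 12 (2R,3S,5R)-5-{(R)-hydroxy[4-(TBSO)phenyl]methyl}-2-[4-(TBSO)phenyl]-3-{(2Z)-3-[4-(TBSO)phenyl]prop-2-en-1-yl}oxane
Conditions: 2-methyl-CBS-oxazaborolidine (0.5 equiv, enantiomer chosen for the C7 configuration of 12), catecholborane (1.5 equiv), toluene, −78 → −40 °C; then H2O
Reagents that add atoms: none
Why: Corey–Bakshi–Shibata reduction of an aryl alkyl ketone: with the aryl group as the large substituent, the chosen oxazaborolidine enantiomer should deliver hydride to the face that gives the (R)-carbinol under catalyst control, and catecholborane at low temperature leaves the alkene and the silyl ethers untouched.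

Step 6
Reactants: 12 (2R,3S,5R)-5-{(R)-hydroxy[4-(TBSO)phenyl]methyl}-2-[4-(TBSO)phenyl]-3-{(2Z)-3-[4-(TBSO)phenyl]prop-2-en-1-yl}oxane
Product: 13 (2R,3S,5R)-5-{(R)-hydroxy[4-(TBSO)phenyl]methyl}-2-[4-(TBSO)phenyl]-3-{(2E)-3-[4-(TBSO)phenyl]prop-2-en-1-yl}oxane
Conditions: PhSSPh (0.2 equiv), hν (365 nm), THF, rt
Reagents that add atoms: none
Why: Thiyl-radical-mediated alkene isomerisation: reversible addition of the phenylthiyl radical to the styrenyl double bond allows rotation and re-elimination until the thermodynamically favoured conjugated E alkene predominates, without touching the four stereocentres.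

Step 7
Reactants: 13 (2R,3S,5R)-5-{(R)-hydroxy[4-(TBSO)phenyl]methyl}-2-[4-(TBSO)phenyl]-3-{(2E)-3-[4-(TBSO)phenyl]prop-2-en-1-yl}oxane
Product: 14 (2R,3S,5R)-5-[(R)-hydroxy(4-hydroxyphenyl)methyl]-2-(4-hydroxyphenyl)-3-[(2E)-3-(4-hydroxyphenyl)prop-2-en-1-yl]oxane (CNP0182155.1)
Conditions: Bu4NF (3.3 equiv), AcOH (3.3 equiv), THF, 0 °C
Reagents that add atoms: none
Why: Fluoride-induced desilylation of the three aryl silyl ethers, buffered with acetic acid so that no phenoxide persists that could open the C2 benzylic ether or ionise the C7 carbinol through a quinone methide.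

**Compound list**

1 | 4-(tert-butyldimethylsilyloxy)benzaldehyde | CC(C)(C)[Si](C)(C)Oc1ccc(C=O)cc1 | starting material
2 | propane-1,3-diylbis(triphenylphosphonium) dibromide | [Br-].[Br-].c1ccc(cc1)[P+](CCC[P+](c1ccccc1)(c1ccccc1)c1ccccc1)(c1ccccc1)c1ccccc1 | starting material
3 | bis-ylide Ph3P=CH–CH2–CH=PPh3 (propane-1,3-diylidenebis(triphenylphosphorane)) | c1ccc(cc1)P(=CCC=P(c1ccccc1)(c1ccccc1)c1ccccc1)(c1ccccc1)c1ccccc1 | intermediate (not isolated)
4 | (1Z,4Z)-1,5-bis[4-(TBSO)phenyl]penta-1,4-diene | CC(C)(C)[Si](C)(C)Oc1ccc(/C=C\C/C=C\c2ccc(O[Si](C)(C)C(C)(C)C)cc2)cc1 | intermediate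
5 | 2-bromoprop-2-en-1-ol | OCC(Br)=C | starting material
6 | lithium 2-lithioprop-2-en-1-olate | [Li]OCC([Li])=C | intermediate (not isolated)
7 | rac-1-[4-(TBSO)phenyl]-2-methylidenepropane-1,3-diol | CC(C)(C)[Si](C)(C)Oc1ccc(C(O)C(=C)CO)cc1 | intermediate
8 | 2-[4-(TBSO)benzoyl]prop-2-enal | CC(C)(C)[Si](C)(C)Oc1ccc(C(=O)C(=C)C=O)cc1 | intermediate (not isolated)
9 | (2R,3S)-5-[4-(TBSO)benzoyl]-2-[4-(TBSO)phenyl]-3-{(2Z)-3-[4-(TBSO)phenyl]prop-2-en-1-yl}-3,4-dihydro-2H-pyran | CC(C)(C)[Si](C)(C)Oc1ccc(/C=C\C[C@H]2CC(C(=O)c3ccc(O[Si](C)(C)C(C)(C)C)cc3)=CO[C@H]2c2ccc(O[Si](C)(C)C(C)(C)C)cc2)cc1 | intermediate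
10 | lithium enolate of 11 (route numbering): lithium [4-(TBSO)phenyl]{(2R,3S)-2-[4-(TBSO)phenyl]-3-[(2Z)-3-[4-(TBSO)phenyl]prop-2-en-1-yl]oxan-5-ylidene}methanolate | [Li+].CC(C)(C)[Si](C)(C)Oc1ccc(/C=C\C[C@H]2CC(=C([O-])c3ccc(O[Si](C)(C)C(C)(C)C)cc3)CO[C@H]2c2ccc(O[Si](C)(C)C(C)(C)C)cc2)cc1 | intermediate (not isolated)
11 | (2R,3S,5R)-5-[4-(TBSO)benzoyl]-2-[4-(TBSO)phenyl]-3-{(2Z)-3-[4-(TBSO)phenyl]prop-2-en-1-yl}oxane | CC(C)(C)[Si](C)(C)Oc1ccc(/C=C\C[C@H]2C[C@@H](C(=O)c3ccc(O[Si](C)(C)C(C)(C)C)cc3)CO[C@H]2c2ccc(O[Si](C)(C)C(C)(C)C)cc2)cc1 | intermediate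
12 | (2R,3S,5R)-5-{(R)-hydroxy[4-(TBSO)phenyl]methyl}-2-[4-(TBSO)phenyl]-3-{(2Z)-3-[4-(TBSO)phenyl]prop-2-en-1-yl}oxane | CC(C)(C)[Si](C)(C)Oc1ccc(/C=C\C[C@H]2C[C@@H]([C@@H](O)c3ccc(O[Si](C)(C)C(C)(C)C)cc3)CO[C@H]2c2ccc(O[Si](C)(C)C(C)(C)C)cc2)cc1 | intermediate
13 | (2R,3S,5R)-5-{(R)-hydroxy[4-(TBSO)phenyl]methyl}-2-[4-(TBSO)phenyl]-3-{(2E)-3-[4-(TBSO)phenyl]prop-2-en-1-yl}oxane | CC(C)(C)[Si](C)(C)Oc1ccc(/C=C/C[C@H]2C[C@@H]([C@@H](O)c3ccc(O[Si](C)(C)C(C)(C)C)cc3)CO[C@H]2c2ccc(O[Si](C)(C)C(C)(C)C)cc2)cc1 | intermediate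
14 | (2R,3S,5R)-5-[(R)-hydroxy(4-hydroxyphenyl)methyl]-2-(4-hydroxyphenyl)-3-[(2E)-3-(4-hydroxyphenyl)prop-2-en-1-yl]oxane (CNP0182155.1) | Oc1ccc(/C=C/C[C@H]2C[C@@H]([C@@H](O)c3ccc(O)cc3)CO[C@H]2c2ccc(O)cc2)cc1 | target

**Step count and risks**

Total steps: 7. Longest linear sequence: 6 steps (1 → 7 → 9 → 11 → 12 → 13 → 14, or equally 1 → 4 → 9 and onward).

Steps most likely to fail:

Step 3 (proposed new method). The chromium-bound oxadiene may react with low enantiofacial discrimination, or through a stepwise ion-pair pathway that erodes the Z-to-cis transfer, and self-dimerisation of 8 may compete. Fallback with known chemistry: 8 is generated from 7 as before and combined with 4 in toluene at 0 → 40 °C without any Lewis acid. The purely thermal inverse-demand hetero-Diels–Alder reaction of 2-methylene-1,3-dicarbonyl compounds with styrenes is established and should give the cis adduct as a racemate, that is 9 together with its enantiomer, the (2S,3R)-adduct F1. Step 4 then gives 11 together with the (2S,3R,5S)-ketone F2. The oxazaborolidine enantiomer used in step 5 then serves as the resolving agent: it should reduce both ketones to (R)-carbinols, 11 giving 12 and F2 giving the diastereomeric alcohol F3, which is removed by chromatography. This fallback sets out from 7 and 4 and comes back to the route at 12.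

Step 4. Facial selectivity in the C-protonation of enolate 10 may be poor, since a small proton donor can react through more than one ring conformer, and some 1,2-reduction of the aryl ketone may compete. Fallback: starting from 9, enolate 10 is formed as in step 4 and quenched at −78 °C with N-bromosuccinimide to give the 5-bromo ketone F4 (either C5 epimer serves). Treatment with (Me3Si)3SiH, Et3B and air in toluene at −78 °C then reduces the C–Br bond by a radical chain. The planar C5 radical should take its hydrogen atom from the bulky silane on the face away from the C2 and C3 substituents, so that C5 is set by hydrogen-atom transfer instead of proton transfer. This fallback sets out from 9 and comes back at 11.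

Step 1. Z selectivity may erode in one of the two olefinations, or the half-reacted ylide may isomerise by proton transfer into a conjugated allylic ylide; either would put E-alkene or conjugated diene into the key step. Fallback: starting from 1, Colvin homologation (Me3SiCHN2, n-BuLi, THF, −78 °C → rt) gives the aryl alkyne F5. Deprotonation of F5 (n-BuLi) and addition to paraformaldehyde gives the propargylic alcohol F6, and CBr4/PPh3 converts it into the propargylic bromide F7. The bromomagnesium acetylide of F5 (EtMgBr, THF) with CuCl (10 mol %) is coupled with F7 to the skipped diyne F8. Semi-hydrogenation (H2, Pd/CaCO3–Pb(OAc)2, quinoline, EtOAc) then delivers hydrogen syn to both alkynes and should give the Z,Z-diene. This fallback sets out from 1 and comes back at 4.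

**Further compounds**

F1 | step 3 | (2S,3R)-5-[4-(TBSO)benzoyl]-2-[4-(TBSO)phenyl]-3-{(2Z)-3-[4-(TBSO)phenyl]prop-2-en-1-yl}-3,4-dihydro-2H-pyran (enantiomer of 9) | CC(C)(C)[Si](C)(C)Oc1ccc(/C=C\C[C@@H]2CC(C(=O)c3ccc(O[Si](C)(C)C(C)(C)C)cc3)=CO[C@@H]2c2ccc(O[Si](C)(C)C(C)(C)C)cc2)cc1
F2 | step 3 | (2S,3R,5S)-5-[4-(TBSO)benzoyl]-2-[4-(TBSO)phenyl]-3-{(2Z)-3-[4-(TBSO)phenyl]prop-2-en-1-yl}oxane (enantiomer of 11) | CC(C)(C)[Si](C)(C)Oc1ccc(/C=C\C[C@@H]2C[C@H](C(=O)c3ccc(O[Si](C)(C)C(C)(C)C)cc3)CO[C@@H]2c2ccc(O[Si](C)(C)C(C)(C)C)cc2)cc1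
F3 | step 3 | (2S,3R,5S)-5-{(R)-hydroxy[4-(TBSO)phenyl]methyl}-2-[4-(TBSO)phenyl]-3-{(2Z)-3-[4-(TBSO)phenyl]prop-2-en-1-yl}oxane | CC(C)(C)[Si](C)(C)Oc1ccc(/C=C\C[C@@H]2C[C@H]([C@@H](O)c3ccc(O[Si](C)(C)C(C)(C)C)cc3)CO[C@@H]2c2ccc(O[Si](C)(C)C(C)(C)C)cc2)cc1
F4 | step 4 | (2R,3S)-5-bromo-5-[4-(TBSO)benzoyl]-2-[4-(TBSO)phenyl]-3-{(2Z)-3-[4-(TBSO)phenyl]prop-2-en-1-yl}oxane (C5 epimer mixture) | CC(C)(C)[Si](C)(C)Oc1ccc(/C=C\C[C@H]2CC(Br)(C(=O)c3ccc(O[Si](C)(C)C(C)(C)C)cc3)CO[C@H]2c2ccc(O[Si](C)(C)C(C)(C)C)cc2)cc1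
F5 | step 1 | tert-butyl(4-ethynylphenoxy)dimethylsilane | CC(C)(C)[Si](C)(C)Oc1ccc(C#C)cc1
F6 | step 1 | 3-[4-(TBSO)phenyl]prop-2-yn-1-ol | CC(C)(C)[Si](C)(C)Oc1ccc(C#CCO)cc1
F7 | step 1 | [4-(3-bromoprop-1-yn-1-yl)phenoxy](tert-butyl)dimethylsilane | CC(C)(C)[Si](C)(C)Oc1ccc(C#CCBr)cc1
F8 | step 1 | 1,5-bis[4-(TBSO)phenyl]penta-1,4-diyne | CC(C)(C)[Si](C)(C)Oc1ccc(C#CCC#Cc2ccc(O[Si](C)(C)C(C)(C)C)cc2)cc1
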